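**Strategy.** The oxane (O1; C2 with the bromopentenyl chain; C3–Br; C4; C5–Cl; C6 with the enyne chain) is cut at C2–C3 and C6–C5, the two C–C bonds next to the ether carbons. A [4+3] cycloaddition of furan with an oxyallyl cation from 2,2-dimethyl-1,3-dioxan-5-one (as its 4-chloro derivative) forms both bonds and closes the ring in one operation. It exploits the C3–C4–C5 unit held between the two cis ether carbons: furan gives O1, C2, C6 and the first carbon of each chain, its C3=C4 bond is a temporary bridge fixing the 2,6-cis relation, and the acetonide tether sets both oxygens trans to the chains, for later inversion to the cis halides. The meso adduct is desymmetrised by a lipase.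

Key step: step 2

Remark: the oxane numbering given above is used for all monocyclic compounds.
Assumption: the lipase acetylates the hydroxymethyl group shown in 12; if it prefers the other enantiotopic arm, the complementary enzymatic hydrolysis mode gives the same monoacetate.

Step 1
Reactants: 1 2,2-dimethyl-1,3-dioxan-5-one
Product: 3 4-chloro-2,2-dimethyl-1,3-dioxan-5-one (racemic), via silyl enol ether 2 (not isolated)
Conditions: TMSOTf, Et3N, CH2Cl2, 0 °C; then NCS, −78 → 0 °C
Reagents that add atoms: N-chlorosuccinimide, O=C1CCC(=O)N1Cl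
Why: Soft enolisation gives the silyl enol ether, which NCS chlorinates at the enol carbon (α-chlorination of a ketone through its silyl enol ether); the new stereocentre is lost in step 2, so the racemate serves.

Step 2
Reactants: 3 4-chloro-2,2-dimethyl-1,3-dioxan-5-one; 4 furan
Product: 6 meso-8,8-dimethyl-7,9,11-trioxatricyclo[4.3.1.1(2,5)]undec-3-en-10-one, via oxyallyl cation 5 (not isolated)
Conditions: Et3N, (CF3)2CHOH, furan (excess), 0 °C → rt
Reagents that add atoms: none
Why: Proposed new method: Et3N should enolise 3 toward C6 and the ring oxygen should expel chloride to give oxyallyl cation 5, held in the U shape by the isopropylidene tether, which adds across C2 and C5 of furan in a [4+3] cycloaddition that makes the C2–C3 and C6–C5 bonds of the future oxane together. The closest known reactions are the [4+3] cycloaddition of α-chloro ketones with furan under amine base in fluorinated alcohols and the [4+3] cycloadditions of α-alkoxy oxyallyl cations made from α-keto acetals; a cyclic oxyallyl cation flanked by two ring oxygens is not known to have been used. The seven-membered carbocycle closes by the (4π+2π) cycloaddition itself, concerted or through furan alkylation followed by enolate-to-oxocarbenium closure, and the oxane ring closes with it, its oxygen and both ether carbons coming from furan. Addition to one face of furan fixes the cis relation of the two ether carbons (the former furan C3=C4 bond is a temporary bridge), the tether forces both acetal oxygens onto one face, and the compact (endo, boat-like) transition state should put the O–CMe2–O bridge on the side of the ether oxygen, so that each acetal oxygen is trans to the neighbouring bridgehead–vinyl bond. The step needs compact over extended selectivity and ring closure over simple alkylation of furan or solvent capture; the gem-dimethyl group would clash with furan C3 and C4 in the extended mode, and the ionising, weakly nucleophilic solvent, excess furan and low temperature favour cycloaddition. Because 6 is meso, no enantiocontrol is needed at this stage.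

Step 3
Reactants: 6 tricyclic ketone
Product: 7 8,8-dimethyl-7,9,11-trioxatricyclo[4.3.1.1(2,5)]undec-3-en-10-ol (C10 epimers)
Conditions: NaBH4, MeOH, 0 °C
Reagents that add atoms: none
Why: Hydride reduction of the ketone (carbonyl reduction); either face gives a usable alcohol because the carbinol centre is removed in step 5.

Step 4
Reactants: 7 tricyclic alcohol
Product: 8 O-(8,8-dimethyl-7,9,11-trioxatricyclo[4.3.1.1(2,5)]undec-3-en-10-yl) S-methyl carbonodithioate
Conditions: NaH, CS2, THF, 0 °C → rt; then MeI
Reagents that add atoms: carbon disulfide, S=C=S; iodomethane, CI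
Why: Addition of the alkoxide to CS2 and S-methylation give the xanthate (first stage of the Barton–McCombie deoxygenation); no ring stereocentre is touched.

Step 5
Reactants: 8 xanthate
Product: 9 meso-8,8-dimethyl-7,9,11-trioxatricyclo[4.3.1.1(2,5)]undec-3-ene
Conditions: n-Bu3SnH, AIBN (cat.), toluene, 110 °C
Reagents that add atoms: none
Why: Barton–McCombie radical deoxygenation; the secondary radical is flanked only by C–O bonds that do not fragment and should be reduced by the stannane before it can add across the ring to the alkene.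

Step 6
Reactants: 9 tricyclic alkene
Product: 11 meso-(3,3-dimethyl-2,4,7-trioxabicyclo[3.3.1]nonane-6,8-diyl)dimethanol, via ozonide 10 (not isolated)
Conditions: O3, CH2Cl2, −78 °C; then NaBH4, MeOH, −78 → 0 °C
Reagents that add atoms: ozone, [O-][O+]=O
Why: Ozonolysis cleaves the temporary etheno bridge and NaBH4 reduces the ozonide directly to the diol, so the α-oxygenated aldehydes are not exposed to epimerising conditions and C2 and C6 keep the cis relation set in step 2.

Step 7
Reactants: 11 meso diol
Product: 12 monoacetate of 11, acetylated on the CH2OH at C2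
Conditions: Burkholderia cepacia lipase, vinyl acetate, t-BuOMe, rt
Reagents that add atoms: vinyl acetate, CC(=O)OC=C
Why: Lipase-catalysed acylation of one of the two enantiotopic hydroxymethyl groups of a meso diol (enzymatic desymmetrisation), which fixes the absolute configuration of all four ring stereocentres at once.

Step 8
Reactants: 12 monoacetate
Product: 14 diol with C6–CH2–O and C5–O joined as acetonide, free C3–OH and C2–CH2OH, via rearranged acetate 13 (not isolated)
Conditions: CSA (cat.), acetone, rt; then K2CO3, MeOH, rt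
Reagents that add atoms: none
Why: Acid-catalysed acetal migration under thermodynamic control: the strained diaxial 3,5-acetonide opens to its oxocarbenium ion and recloses on the only free primary hydroxyl to give the trans-fused all-equatorial 1,3-dioxane, and methanolysis (transesterification) then removes the acetate; no stereocentre changes.

Step 9
Reactants: 14 diol
Product: 16 primary triflate at C2–CH2 with C3–OTBS, via hydroxy triflate 15 (not isolated)
Conditions: Tf2O, 2,6-lutidine, CH2Cl2, −78 °C; then TBSOTf, −78 → 0 °C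
Reagents that add atoms: triflic anhydride, O=S(=O)(OS(=O)(=O)C(F)(F)F)C(F)(F)F; tert-butyldimethylsilyl triflate, CC(C)(C)[Si](C)(C)OS(=O)(=O)C(F)(F)F
Why: At −78 °C Tf2O sulfonylates the primary hydroxyl much faster than the flanked secondary one, which is then silylated in the same flask (selective triflation followed by silyl protection).

Step 10
Reactants: 16 triflate; 17 but-1-yne
Product: 18 C2-(pent-2-yn-1-yl) compound with C3–OTBS and the 5,6-acetonide
Conditions: n-BuLi, THF, −78 °C (on 17); then 16, DMPU, −78 → −20 °C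
Reagents that add atoms: none
Why: SN2 alkylation of lithium but-1-ynide by the primary triflate (acetylide alkylation), which at low temperature is faster than any reaction at the silyl ether or the acetal.

Step 11
Reactants: 18 alkyne
Product: 20 C2-[(2E)-3-bromopent-2-en-1-yl] compound, via alkenylzirconium 19 (not isolated)
Conditions: Cp2Zr(H)Cl (slight excess), THF, rt; then NBS, 0 °C
Reagents that add atoms: N-bromosuccinimide, O=C1CCC(=O)N1Br
Why: syn-Hydrozirconation should place zirconium on the alkyne carbon remote from the branched, oxygenated ring carbon (steric control, helped by equilibration with the slight excess of hydride), and bromodezirconation with NBS goes with retention, so H and Br end up cis and the bromoalkene is E.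

Step 12
Reactants: 20 bromoalkene acetonide
Product: 21 diol with C6–CH2OH and C5–OH free, C3–OTBS kept
Conditions: PPTS, MeOH, rt
Reagents that add atoms: none
Why: Acid-catalysed transacetalisation in methanol removes the 1,3-dioxane acetonide faster than the hindered secondary TBS ether is cleaved.

Step 13
Reactants: 21 diol
Product: 23 primary triflate at C6–CH2 with C5–OTMS and C3–OTBS, via hydroxy triflate 22 (not isolated)
Conditions: Tf2O, 2,6-lutidine, CH2Cl2, −78 °C; then TMSOTf, −78 °C
Reagents that add atoms: triflic anhydride, O=S(=O)(OS(=O)(=O)C(F)(F)F)C(F)(F)F; trimethylsilyl triflate, C[Si](C)(C)OS(=O)(=O)C(F)(F)F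
Why: As in step 9, selective triflation of the primary hydroxyl, then silylation of the secondary hydroxyl as a labile TMS ether that keeps an alkoxide from forming in step 14.

Step 14
Reactants: 23 triflate; 24 1,4-bis(trimethylsilyl)buta-1,3-diyne
Product: 26 C6-[5-(trimethylsilyl)penta-2,4-diyn-1-yl] compound with free C5–OH, via silyl ether 25 (not isolated)
Conditions: MeLi·LiBr, THF, 0 °C → rt (on 24); then 23, HMPA, −78 °C; then 1 M HCl (aq), THF, 0 °C
Reagents that add atoms: none
Why: MeLi cleaves one C–Si bond of 24 to give lithium (trimethylsilyl)butadiynide, which displaces the primary triflate (SN2, acetylide alkylation), and the acidic work-up removes the O–TMS group but neither the alkynyl silane nor the TBS ether.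

Step 15
Reactants: 26 diynyl alcohol
Product: 28 C5 chloride (axial, cis to the C6 chain), via secondary triflate 27 (not isolated)
Conditions: Tf2O, pyridine, CH2Cl2, −20 °C; then n-Bu4NCl, −20 °C → rt
Reagents that add atoms: tetrabutylammonium chloride, CCCC[N+](CCCC)(CCCC)CCCC.[Cl-]
Why: The equatorial C5 triflate is displaced by chloride with inversion (SN2), which gives the axial chloride cis to the C6 side chain.

Step 16
Reactants: 28 chloro diyne
Product: 30 C6-[(2Z)-5-(trimethylsilyl)pent-2-en-4-yn-1-yl] compound, via alkenylborane 29 (not isolated)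
Conditions: Cy2BH, THF, 0 °C; then AcOH, 50 °C
Reagents that add atoms: none
Why: Dicyclohexylborane adds syn to the alkyl-substituted triple bond of the 1-silyl-1,3-diyne with boron next to the remaining alkyne (hydroboration), and protonolysis with acetic acid goes with retention to give the Z enyne; the trisubstituted bromoalkene is too hindered to react.

Step 17
Reactants: 30 silyl enyne
Product: 31 (2R,3S,5S,6S)-2-[(2E)-3-bromopent-2-en-1-yl]-5-chloro-6-[(2Z)-pent-2-en-4-yn-1-yl]oxan-3-ol
Conditions: n-Bu4NF, THF, 0 °C → rt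
Reagents that add atoms: none
Why: Fluoride cleaves both the secondary TBS ether and the alkynyl C–Si bond (desilylation) without touching the stereocentres.

Step 18
Reactants: 31 alcohol
Product: 32 (2R,3R,5S,6S)-3-bromo-2-[(2E)-3-bromopent-2-en-1-yl]-5-chloro-6-[(2Z)-pent-2-en-4-yn-1-yl]oxane
Conditions: CBr4, (n-C8H17)3P, toluene, 70 °C
Reagents that add atoms: tetrabromomethane, BrC(Br)(Br)Br
Why: Appel-type bromination: the alkoxyphosphonium ion of the equatorial C3 alcohol is displaced by bromide with inversion (SN2), which gives the axial bromide cis to the C2 side chain.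

**Compound list**

1 | 2,2-dimethyl-1,3-dioxan-5-one | CC1(C)OCC(=O)CO1 | starting material
2 | 2,2-dimethyl-5-(trimethylsilyloxy)-4H-1,3-dioxine (silyl enol ether, not isolated) | CC1(C)OCC(O[Si](C)(C)C)=CO1 | intermediate
3 | 4-chloro-2,2-dimethyl-1,3-dioxan-5-one (racemic) | CC1(C)OCC(=O)C(Cl)O1 | intermediate
4 | furan | c1ccoc1 | starting material
5 | 2,2-dimethyl-2H-1,3-dioxin-1-ium-5-olate (oxyallyl cation as zwitterion, not isolated) | CC1(C)OC=C([O-])C=[O+]1 | intermediate
6 | meso-8,8-dimethyl-7,9,11-trioxatricyclo[4.3.1.1(2,5)]undec-3-en-10-one; O7–C8–O9 bridge on the side of the ether oxygen O11, carbonyl on the side of the C3=C4 bond | O=C1[C@H]2OC(C)(C)O[C@@H]1[C@H]1C=C[C@@H]2O1 | intermediate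
7 | 8,8-dimethyl-7,9,11-trioxatricyclo[4.3.1.1(2,5)]undec-3-en-10-ol (C10 epimers; centre removed in step 5, so no descriptor at C10) | OC1[C@H]2OC(C)(C)O[C@@H]1[C@H]1C=C[C@@H]2O1 | intermediate
8 | O-(8,8-dimethyl-7,9,11-trioxatricyclo[4.3.1.1(2,5)]undec-3-en-10-yl) S-methyl carbonodithioate | CSC(=S)OC1[C@H]2OC(C)(C)O[C@@H]1[C@H]1C=C[C@@H]2O1 | intermediate
9 | meso-8,8-dimethyl-7,9,11-trioxatricyclo[4.3.1.1(2,5)]undec-3-ene | C1[C@H]2OC(C)(C)O[C@@H]1[C@H]1C=C[C@@H]2O1 | intermediate
10 | ozonide of 9 (1,2,4-trioxolane on the former C3=C4 bond, not isolated) | C4(O5)[C@@H]1O[C@H](C5OO4)[C@@H](OC2(C)C)C[C@H]1O2 | intermediate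
11 | meso-(3,3-dimethyl-2,4,7-trioxabicyclo[3.3.1]nonane-6,8-diyl)dimethanol, i.e. cis-2,6-bis(hydroxymethyl)oxane-3,5-diol 3,5-acetonide, each CH2OH trans to the neighbouring acetal oxygen | OC[C@@H]1O[C@H](CO)[C@@H](OC2(C)C)C[C@H]1O2 | intermediate
12 | monoacetate of 11, acetate on the CH2OH at C2 | OC[C@@H]1O[C@H](COC(C)=O)[C@@H](OC2(C)C)C[C@H]1O2 | intermediate
13 | oxane with C6–CH2–O and C5–O joined as acetonide (trans-fused 1,3-dioxane), free C3–OH, C2–CH2OAc, all four ring substituents equatorial (not isolated) | CC2(C)OC[C@@H]1O[C@H](COC(C)=O)[C@@H](O)C[C@H]1O2 | intermediate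
14 | as 13 with C2–CH2OH (diol) | CC2(C)OC[C@@H]1O[C@H](CO)[C@@H](O)C[C@H]1O2 | intermediate
15 | primary triflate of 14 with free C3–OH (not isolated) | CC2(C)OC[C@@H]1O[C@H](COS(=O)(=O)C(F)(F)F)[C@@H](O)C[C@H]1O2 | intermediate
16 | C2–CH2OTf, C3–OTBS, 5,6-acetonide | CC2(C)OC[C@@H]1O[C@H](COS(=O)(=O)C(F)(F)F)[C@@H](O[Si](C)(C)C(C)(C)C)C[C@H]1O2 | intermediate
17 | but-1-yne | CCC#C | starting material
18 | C2-(pent-2-yn-1-yl), C3–OTBS, 5,6-acetonide | CC2(C)OC[C@@H]1O[C@H](CC#CCC)[C@@H](O[Si](C)(C)C(C)(C)C)C[C@H]1O2 | intermediate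
19 | alkenylzirconocene chloride, Zr on the ethyl-bearing alkene carbon, cis to H (not isolated; cyclopentadienyl rings written as σ-bonded C5H5) | CC2(C)OC[C@@H]1O[C@H](C/C=C(/[Zr](Cl)(C3C=CC=C3)C3C=CC=C3)CC)[C@@H](O[Si](C)(C)C(C)(C)C)C[C@H]1O2 | intermediate
20 | C2-[(2E)-3-bromopent-2-en-1-yl], C3–OTBS, 5,6-acetonide | CC2(C)OC[C@@H]1O[C@H](C/C=C(/Br)CC)[C@@H](O[Si](C)(C)C(C)(C)C)C[C@H]1O2 | intermediate
21 | as 20 without acetonide: C6–CH2OH and equatorial C5–OH | OC[C@@H]1O[C@H](C/C=C(/Br)CC)[C@@H](O[Si](C)(C)C(C)(C)C)C[C@H]1O | intermediate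
22 | primary triflate of 21 with free C5–OH (not isolated) | FC(F)(F)S(=O)(=O)OC[C@@H]1O[C@H](C/C=C(/Br)CC)[C@@H](O[Si](C)(C)C(C)(C)C)C[C@H]1O | intermediate
23 | C6–CH2OTf, C5–OTMS, C3–OTBS | FC(F)(F)S(=O)(=O)OC[C@@H]1O[C@H](C/C=C(/Br)CC)[C@@H](O[Si](C)(C)C(C)(C)C)C[C@H]1O[Si](C)(C)C | intermediate
24 | 1,4-bis(trimethylsilyl)buta-1,3-diyne | C[Si](C)(C)C#CC#C[Si](C)(C)C | starting material
25 | C6-[5-(trimethylsilyl)penta-2,4-diyn-1-yl], C5–OTMS, C3–OTBS (not isolated) | C[Si](C)(C)C#CC#CC[C@@H]1O[C@H](C/C=C(/Br)CC)[C@@H](O[Si](C)(C)C(C)(C)C)C[C@H]1O[Si](C)(C)C | intermediate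
26 | as 25 with free equatorial C5–OH | C[Si](C)(C)C#CC#CC[C@@H]1O[C@H](C/C=C(/Br)CC)[C@@H](O[Si](C)(C)C(C)(C)C)C[C@H]1O | intermediate
27 | C5 triflate of 26 (not isolated) | C[Si](C)(C)C#CC#CC[C@@H]1O[C@H](C/C=C(/Br)CC)[C@@H](O[Si](C)(C)C(C)(C)C)C[C@H]1OS(=O)(=O)C(F)(F)F | intermediate
28 | C5 chloride, axial and cis to the C6 chain; silyl diyne, C3–OTBS | C[Si](C)(C)C#CC#CC[C@@H]1O[C@H](C/C=C(/Br)CC)[C@@H](O[Si](C)(C)C(C)(C)C)C[C@@H]1Cl | intermediate
29 | alkenyl(dicyclohexyl)borane, boron on the alkene carbon next to the alkyne, cis to H (not isolated) | C[Si](C)(C)C#C/C(B(C3CCCCC3)C3CCCCC3)=C\C[C@@H]1O[C@H](C/C=C(/Br)CC)[C@@H](O[Si](C)(C)C(C)(C)C)C[C@@H]1Cl | intermediate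
30 | C6-[(2Z)-5-(trimethylsilyl)pent-2-en-4-yn-1-yl], C5–Cl, C3–OTBS | C[Si](C)(C)C#C/C=C\C[C@@H]1O[C@H](C/C=C(/Br)CC)[C@@H](O[Si](C)(C)C(C)(C)C)C[C@@H]1Cl | intermediate
31 | (2R,3S,5S,6S)-2-[(2E)-3-bromopent-2-en-1-yl]-5-chloro-6-[(2Z)-pent-2-en-4-yn-1-yl]oxan-3-ol | C#C/C=C\C[C@@H]1O[C@H](C/C=C(/Br)CC)[C@@H](O)C[C@@H]1Cl | intermediate
32 | (2R,3R,5S,6S)-3-bromo-2-[(2E)-3-bromopent-2-en-1-yl]-5-chloro-6-[(2Z)-pent-2-en-4-yn-1-yl]oxane | C#C/C=C\C[C@@H]1O[C@H](C/C=C(/Br)CC)[C@H](Br)C[C@@H]1Cl | target

**Step count and risks**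

Total step count: 18. Longest linear sequence: 18 steps (1 → 32).

Steps most likely to fail:

1. Step 2 (proposed new method). The oxyallyl cation may be captured by the solvent or may only alkylate furan without closing the second bond, or the compact and extended modes may not be well separated. The fallback sets out from furan 4 and returns to the route at ketone 6, using known chemistry only. Furan and 1,1,3-trichloroacetone (Et3N, CF3CH2OH) give, by the known [4+3] cycloaddition of α-chloro ketones, 2,4-dichloro-8-oxabicyclo[3.2.1]oct-6-en-3-one F1. Zn–Cu couple with NH4Cl in MeOH removes both chlorines to give meso-8-oxabicyclo[3.2.1]oct-6-en-3-one F2. LiN(i-Pr)2 followed by 2-(phenylsulfonyl)-3-phenyloxaziridine hydroxylates the enolate from the exo face (the side of the ether bridge) to give racemic 2-exo-hydroxy-8-oxabicyclo[3.2.1]oct-6-en-3-one F3. The same operation with two equivalents of base gives meso-2-exo,4-exo-dihydroxy-8-oxabicyclo[3.2.1]oct-6-en-3-one F4. 2,2-Dimethoxypropane and CSA close the diaxial diol to the acetonide 6.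

2. Step 11. Zirconium hydride may add across the dialkyl alkyne with poor regioselectivity, giving a mixture of regioisomeric bromoalkenes. The fallback sets out from triflate 16 and returns at bromoalkene 20, and fixes geometry and regiochemistry in a separate building block. NaI in acetone gives the primary iodide F5. KOt-Bu in THF eliminates HI to the exocyclic enol ether F6. 9-BBN-H adds with boron on the methylene carbon and hydrogen delivered axially at C2 to give the B-alkyl borane F7, used in the same flask. A B-alkyl Suzuki–Miyaura coupling (PdCl2(dppf), Cs2CO3, DMF–H2O) with (E)-2-bromo-1-iodobut-1-ene F8, made from but-1-yne 17 and IBr by anti addition, then gives 20; the C–I bond should couple with retention in preference to the C–Br bond.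

3. Step 18. The substitution may be slow because the incoming bromide must pass the axial chlorine at C5, so that elimination or participation of the ring oxygen (ring contraction) takes over. The fallback sets out from 20 and returns at 32, and brings the bromine in first, before any axial halogen is present. n-Bu4NF frees the C3 hydroxyl to give the alcohol F9. CBr4 and (n-C8H17)3P give the axial C3 bromide F10 with inversion. PPTS in MeOH removes the acetonide to give the diol F11. Tf2O with 2,6-lutidine and then TMSOTf give the triflate silyl ether F12. Lithium (trimethylsilyl)butadiynide at −78 °C and acidic work-up give the diynyl alcohol F13. Tf2O with pyridine and then n-Bu4NCl give the axial C5 chloride F14 with inversion. Cy2BH followed by AcOH gives the silyl Z enyne F15. K2CO3 in MeOH removes the alkynyl silane to give 32.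

**Further compounds**

F1 | step 2 | 2,4-dichloro-8-oxabicyclo[3.2.1]oct-6-en-3-one (C2/C4 epimers) | O=C1C(Cl)[C@@H]2C=C[C@@H](O2)C1Cl
F2 | step 2 | meso-8-oxabicyclo[3.2.1]oct-6-en-3-one | O=C1C[C@@H]2C=C[C@@H](O2)C1
F3 | step 2 | 2-exo-hydroxy-8-oxabicyclo[3.2.1]oct-6-en-3-one (racemic, one enantiomer drawn) | O=C1C[C@@H]2C=C[C@@H](O2)[C@H]1O
F4 | step 2 | meso-2-exo,4-exo-dihydroxy-8-oxabicyclo[3.2.1]oct-6-en-3-one | O=C1[C@@H](O)[C@@H]2C=C[C@@H](O2)[C@H]1O
F5 | step 11 | C2–CH2I analogue of 16 | CC2(C)OC[C@@H]1O[C@H](CI)[C@@H](O[Si](C)(C)C(C)(C)C)C[C@H]1O2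
F6 | step 11 | exocyclic enol ether (C2=CH2), C3–OTBS, 5,6-acetonide | CC2(C)OC[C@@H]1OC(=C)[C@@H](O[Si](C)(C)C(C)(C)C)C[C@H]1O2
F7 | step 11 | B-alkyl-9-borabicyclo[3.3.1]nonane, boron on the C2 methylene | CC2(C)OC[C@@H]1O[C@H](CB3C4CCCC3CCC4)[C@@H](O[Si](C)(C)C(C)(C)C)C[C@H]1O2
F8 | step 11 | (E)-2-bromo-1-iodobut-1-ene | I/C=C(/Br)CC
F9 | step 18 | C3 alcohol from 20 (TBS removed, acetonide kept) | CC2(C)OC[C@@H]1O[C@H](C/C=C(/Br)CC)[C@@H](O)C[C@H]1O2
F10 | step 18 | axial C3 bromide with 5,6-acetonide | CC2(C)OC[C@@H]1O[C@H](C/C=C(/Br)CC)[C@H](Br)C[C@H]1O2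
F11 | step 18 | C3 bromide with C6–CH2OH and C5–OH | OC[C@@H]1O[C@H](C/C=C(/Br)CC)[C@H](Br)C[C@H]1O
F12 | step 18 | C3 bromide with C6–CH2OTf and C5–OTMS | FC(F)(F)S(=O)(=O)OC[C@@H]1O[C@H](C/C=C(/Br)CC)[C@H](Br)C[C@H]1O[Si](C)(C)C
F13 | step 18 | C3 bromide with the silyl diynyl chain at C6 and free C5–OH | C[Si](C)(C)C#CC#CC[C@@H]1O[C@H](C/C=C(/Br)CC)[C@H](Br)C[C@H]1O
F14 | step 18 | C3 bromide, C5 chloride, silyl diynyl chain | C[Si](C)(C)C#CC#CC[C@@H]1O[C@H](C/C=C(/Br)CC)[C@H](Br)C[C@@H]1Cl
F15 | step 18 | C-silyl derivative of 32 | C[Si](C)(C)C#C/C=C\C[C@@H]1O[C@H](C/C=C(/Br)CC)[C@H](Br)C[C@@H]1Cl
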